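**Plan**
- Retrosynthetic cuts, in order: C3a–C4 (ring A is opened to a 2-methoxyvinyl ketone chain on an oxolan-2-ylidene); then the C7=C7a unsaturation and the C7–C7a bond (chain removed from an oxolane acetal); last O1–C7a and C2–C3 (oxolane opened to an acyclic allyl carbamate plus acetaldehyde).
- Enabling feature: the ring O1–C2–C3–C3a–C7a is a γ-lactol in disguise. C7a, the enol-ether carbon of the vinylogous ester O1–C7a=C7–C6=O in ring A, is at carbonyl level and C3 is β to it, so C3–C3a–C7a is a homoenolate and C2=O1 is the carbonyl of acetaldehyde (formal [3+2]).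
- Forward order: E-allyl carbamate 5 → oxolane acetal 10 (key step) → chain C7–C6–C5–C4 attached at C7a (13) → dehydrogenation to 15 → ring A closed onto C3a (16).
- Stereochemistry: C2 and C3 arise together in the key step (absolute sense from the chiral diamine, anti relation from the chair transition state of the E-alkene). C3a is set in the ring closure, C4 entering anti to the C3 aryl group. C5 is set by equilibration next to the ketone (methoxy equatorial, trans to the pseudo-axial allyl).
- Helper groups: the N,N-diisopropylcarbamate (directs lithiation, masks the C7a carbonyl, leaves in the key step) and the acetal methoxy at C7a (leaves in step 6).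

Key step: step 4

The route needs the (R)-lithium compound from the diamine-controlled deprotonation of 5 and therefore uses the enantiomer of sparteine that gives it.

Locants C2, C3, C3a, C4–C7, C7a and O1 are those of the benzofuranone target throughout.

Step 1
Reactants: 1 3,4,5-trimethoxybenzaldehyde; 2 pent-4-enal
Product: 3 (2E)-2-(prop-2-en-1-yl)-3-(3,4,5-trimethoxyphenyl)prop-2-enal
Conditions: NaOH, MeOH/H2O, 0 °C → rt, slow addition of 2
Reagents that add atoms: none
Why: Crossed aldol condensation in which the non-enolisable aryl aldehyde is the only good acceptor, and E1cB dehydration should give the E-enal (aryl trans to formyl) as the stable isomer.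

Step 2
Reactants: 3 (2E)-2-(prop-2-en-1-yl)-3-(3,4,5-trimethoxyphenyl)prop-2-enal
Product: 4 (2E)-2-(prop-2-en-1-yl)-3-(3,4,5-trimethoxyphenyl)prop-2-en-1-ol
Conditions: NaBH4, CeCl3·7H2O, MeOH, 0 °C
Reagents that add atoms: none
Why: Luche reduction is selective for 1,2-addition to the enal and leaves both alkenes and the alkene geometry untouched.

Step 3
Reactants: 4 (2E)-2-(prop-2-en-1-yl)-3-(3,4,5-trimethoxyphenyl)prop-2-en-1-ol
Product: 5 (2E)-2-(prop-2-en-1-yl)-3-(3,4,5-trimethoxyphenyl)prop-2-en-1-yl N,N-di(propan-2-yl)carbamate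
Conditions: NaH, THF, 0 °C; i-Pr2NCOCl, reflux
Reagents that add atoms: N,N-diisopropylcarbamoyl chloride CC(C)N(C(C)C)C(Cl)=O
Why: O-Carbamoylation of the alkoxide installs the group that directs α-lithiation and makes the allyl unit a homoenolate equivalent.

Step 4
Reactants: 5 (2E)-2-(prop-2-en-1-yl)-3-(3,4,5-trimethoxyphenyl)prop-2-en-1-yl N,N-di(propan-2-yl)carbamate; 6 acetaldehyde
Product: 10 (4S,5S)-2-methoxy-5-methyl-3-(prop-2-en-1-yl)-4-(3,4,5-trimethoxyphenyl)oxolane (mixture at oxolane C2 and C3, that is C7a and C3a), via lithium compound 7 (not isolated), via titanium compound 8 (not isolated), via homoaldol adduct 9 (not isolated)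
Conditions: n-BuLi, sparteine (the antipode that furnishes (R)-7), toluene, −78 °C; Ti(OiPr)4, −78 °C; CH3CHO, −78 → −20 °C; then MeOH, MeSO3H, 0 °C → rt
Reagents that add atoms: methanol CO
Why: Carbamate-directed, diamine-controlled deprotonation at the allylic O–CH2 gives lithium compound 7, which Ti(OiPr)4 converts with inversion into the α-titanated carbamate 8; this adds to acetaldehyde at its γ-carbon (benzylic C3) through a chair six-membered transition state, and the γ-hydroxy enol carbamate 9 is cyclised in the same flask by acid (protonation at C3a, capture of the carbamoyloxy carbenium ion at C7a by the new hydroxyl, loss of the carbamate, trapping by methanol). The closest known reaction type is the Hoppe asymmetric homoaldol reaction of 2-alkenyl carbamates, followed by the usual conversion of the adducts into γ-lactol ethers. One ring, the oxolane, is closed, by 5-exo-trig attack of O1 on the cationic C7a. C3 and C2 are set together: the face of the allyl unit is fixed by the configuration at the titanium-bearing carbon (diamine control), and the E geometry of C3=C3a places the aryl group equatorial in the chair, so the anti adduct and hence the trans-2-methyl-3-aryl oxolane should result. The step needs γ- over α-attack and anti over syn selectivity, which the closed transition state on tetravalent titanium and the single E geometry of 5 should secure; the centres at C3a and C7a are left as mixtures on purpose because both are flattened later.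

Step 5
Reactants: 11 3,3-dimethoxybutan-2-one
Product: 12 2-methoxy-3-(trimethylsilyloxy)buta-1,3-diene
Conditions: TMSOTf (2.2 equiv), Et3N, CH2Cl2, 0 °C → rt
Reagents that add atoms: trimethylsilyl trifluoromethanesulfonate C[Si](C)(C)OS(=O)(=O)C(F)(F)F
Why: Soft enolisation silylates the only enolisable position, and the same reagent pair then removes methanol from the now allylic ketal to give the methyl enol ether.

Step 6
Reactants: 10 (4S,5S)-2-methoxy-5-methyl-3-(prop-2-en-1-yl)-4-(3,4,5-trimethoxyphenyl)oxolane; 12 2-methoxy-3-(trimethylsilyloxy)buta-1,3-diene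
Product: 13 3-methoxy-1-[(4S,5S)-5-methyl-3-(prop-2-en-1-yl)-4-(3,4,5-trimethoxyphenyl)oxolan-2-yl]but-3-en-2-one (mixture at oxolane C2 and C3)
Conditions: TMSOTf (0.1 equiv), CH2Cl2, −78 °C
Reagents that add atoms: none
Why: Mukaiyama-type addition of the silyl enol ether terminus of 12 to the cyclic oxocarbenium ion from 10 forms C7–C7a; only the exocyclic methoxy group ionises, so the O1–C7a bond stays, and silyl transfer makes attack through this terminus the only product-forming path.

Step 7
Reactants: 13 3-methoxy-1-[(4S,5S)-5-methyl-3-(prop-2-en-1-yl)-4-(3,4,5-trimethoxyphenyl)oxolan-2-yl]but-3-en-2-one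
Product: 15 3-methoxy-1-[(4S,5S)-5-methyl-3-(prop-2-en-1-yl)-4-(3,4,5-trimethoxyphenyl)oxolan-2-ylidene]but-3-en-2-one (mixture at oxolane C3 and of alkene isomers), via silyl dienol ether 14 (not isolated)
Conditions: TMSOTf, Et3N, CH2Cl2, 0 °C; then Pd(OAc)2, MeCN, rt
Reagents that add atoms: none
Why: Soft enolisation toward C7 (the only α-CH2) avoids an alkoxide-expelling enolate, and Saegusa–Ito oxidation of 14 (palladium enolate, β-hydride loss of the C7a hydrogen) should give the β-alkoxy enone, that is the vinylogous ester C7=C7a–O1.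

Step 8
Reactants: 15 3-methoxy-1-[(4S,5S)-5-methyl-3-(prop-2-en-1-yl)-4-(3,4,5-trimethoxyphenyl)oxolan-2-ylidene]but-3-en-2-one
Product: 16 (2S,3R,3aR,5R)-5-methoxy-2-methyl-3a-(prop-2-en-1-yl)-3-(3,4,5-trimethoxyphenyl)-3,3a,4,5-tetrahydro-1-benzofuran-6(2H)-one
Conditions: KOtBu (0.2 equiv), t-BuOH/THF, 0 °C → rt
Reagents that add atoms: none
Why: Proposed new method: catalytic base removes the only acidic proton (C3a–H, γ to the C6 carbonyl through C7=C7a) to give the 3-oxido-hexatriene C3a=C7a–C7=C6(O−)–C5=C4, which should close by oxyanion-accelerated disrotatory 6π-electrocyclisation (equally a 6-endo vinylogous Michael addition of C3a to C4); C4 should approach the flat C3a on the face opposite the C3 aryl group so that allyl ends cis to aryl, and reprotonation at C5 under the equilibrating conditions should favour the epimer with equatorial methoxy trans to the pseudo-axial allyl; the closest known reaction types are the anion-accelerated electrocyclisation of hexatrienolates to cyclohexenones and intramolecular Michael additions of dienolates.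

**Compound list**
1 | 3,4,5-trimethoxybenzaldehyde | O=Cc1cc(OC)c(OC)c(OC)c1 | starting material
2 | pent-4-enal | C=CCCC=O | starting material
3 | (2E)-2-(prop-2-en-1-yl)-3-(3,4,5-trimethoxyphenyl)prop-2-enal | O=C/C(CC=C)=C/c1cc(OC)c(OC)c(OC)c1 | intermediate
4 | (2E)-2-(prop-2-en-1-yl)-3-(3,4,5-trimethoxyphenyl)prop-2-en-1-ol | OC/C(CC=C)=C/c1cc(OC)c(OC)c(OC)c1 | intermediate
5 | (2E)-2-(prop-2-en-1-yl)-3-(3,4,5-trimethoxyphenyl)prop-2-en-1-yl N,N-di(propan-2-yl)carbamate | CC(C)N(C(C)C)C(=O)OC/C(CC=C)=C/c1cc(OC)c(OC)c(OC)c1 | intermediate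
6 | acetaldehyde | CC=O | starting material
7 | (1R,2E)-1-lithio derivative of 5 (formed as its sparteine complex) | [Li][C@@H](OC(=O)N(C(C)C)C(C)C)/C(CC=C)=C/c1cc(OC)c(OC)c(OC)c1 | intermediate
8 | (1S,2E)-1-[tri(propan-2-yloxy)titanio] derivative of 5 | CC(C)O[Ti](OC(C)C)(OC(C)C)[C@H](OC(=O)N(C(C)C)C(C)C)/C(CC=C)=C/c1cc(OC)c(OC)c(OC)c1 | intermediate
9 | (1Z,3R,4S)-4-hydroxy-2-(prop-2-en-1-yl)-3-(3,4,5-trimethoxyphenyl)pent-1-en-1-yl N,N-di(propan-2-yl)carbamate | O[C@@H](C)[C@@H](/C(CC=C)=C\OC(=O)N(C(C)C)C(C)C)c1cc(OC)c(OC)c(OC)c1 | intermediate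
10 | (4S,5S)-2-methoxy-5-methyl-3-(prop-2-en-1-yl)-4-(3,4,5-trimethoxyphenyl)oxolane, mixture at C2 and C3 | C=CCC1C(OC)O[C@@H](C)[C@@H]1c1cc(OC)c(OC)c(OC)c1 | intermediate
11 | 3,3-dimethoxybutan-2-one | CC(=O)C(C)(OC)OC | starting material
12 | 2-methoxy-3-(trimethylsilyloxy)buta-1,3-diene | C=C(OC)C(=C)O[Si](C)(C)C | intermediate
13 | 3-methoxy-1-[(4S,5S)-5-methyl-3-(prop-2-en-1-yl)-4-(3,4,5-trimethoxyphenyl)oxolan-2-yl]but-3-en-2-one, mixture at oxolane C2 and C3 | C=CCC1C(CC(=O)C(=C)OC)O[C@@H](C)[C@@H]1c1cc(OC)c(OC)c(OC)c1 | intermediate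
14 | trimethylsilyl dienol ether of 13 (3-methoxy-2-trimethylsilyloxy-buta-1,3-dien-1-yl group on oxolane C2) | C=CCC1C(C=C(O[Si](C)(C)C)C(=C)OC)O[C@@H](C)[C@@H]1c1cc(OC)c(OC)c(OC)c1 | intermediate
15 | 3-methoxy-1-[(4S,5S)-5-methyl-3-(prop-2-en-1-yl)-4-(3,4,5-trimethoxyphenyl)oxolan-2-ylidene]but-3-en-2-one, mixture at oxolane C3 | C=CCC1C(=CC(=O)C(=C)OC)O[C@@H](C)[C@@H]1c1cc(OC)c(OC)c(OC)c1 | intermediate
16 | (2S,3R,3aR,5R)-5-methoxy-2-methyl-3a-(prop-2-en-1-yl)-3-(3,4,5-trimethoxyphenyl)-3,3a,4,5-tetrahydro-1-benzofuran-6(2H)-one | C=CC[C@]12C[C@@H](OC)C(=O)C=C1O[C@@H](C)[C@@H]2c1cc(OC)c(OC)c(OC)c1 | target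

Total step count: 8. Longest linear sequence: 7 steps (steps 1–4 and 6–8; step 5 makes the side-chain reagent).

**Steps most likely to fail**

Step 8. The trienolate may not reach the folded geometry needed for closure (the allyl group sits on the inside of the triene terminus), the 2-methoxyvinyl ketone may oligomerise by intermolecular Michael addition first, or closure may take place on the wrong face. The fallback builds the quaternary centre by lactone enolate chemistry and sets out from 10. Oxidation (CrO3, aqueous H2SO4, acetone, 0 °C) should give the lactone (4S,5S)-5-methyl-3-(prop-2-en-1-yl)-4-(3,4,5-trimethoxyphenyl)oxolan-2-one F1. The acceptor 3-methoxybut-3-en-2-one F2 is made from 11 by acid-catalysed loss of methanol (TsOH, distillation). Deprotonation of F1 with LiN(i-Pr)2 in THF at −78 °C and Michael addition to F2 should give, anti to the aryl group, the keto lactone (3R,4R,5S)-3-(2-methoxy-3-oxobutyl)-5-methyl-3-(prop-2-en-1-yl)-4-(3,4,5-trimethoxyphenyl)oxolan-2-one F3. Intramolecular Claisen condensation (KOtBu, THF) then opens the lactone to (4R)-4-[(1R,2S)-2-hydroxy-1-(3,4,5-trimethoxyphenyl)propyl]-6-methoxy-4-(prop-2-en-1-yl)cyclohexane-1,3-dione F4, and acid (TsOH, toluene) recloses the oxolane by cyclodehydration, coming back to the route at 16. In this variant the O1–C7a bond is opened and made again in the last operation.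

Step 4. The enantioinduction in the diamine-mediated deprotonation of this γ-aryl, 2-allyl carbamate may be insufficient, or the lithium compound may lose its configuration before titanation. The fallback replaces asymmetric deprotonation by an enzymatic resolution and sets out from 5. Deprotonation with n-BuLi and N,N,N',N'-tetramethylethylenediamine, exchange with Ti(OiPr)4 and addition of acetaldehyde should give the racemic anti adduct, that is 9 together with its enantiomer (1Z,3S,4R)-4-hydroxy-2-(prop-2-en-1-yl)-3-(3,4,5-trimethoxyphenyl)pent-1-en-1-yl N,N-di(propan-2-yl)carbamate F5. A lipase (Candida antarctica lipase B, vinyl acetate, hexane) should, by the usual preference for the R carbinol, acylate F5 to its acetate (1Z,3S,4R)-4-acetoxy-2-(prop-2-en-1-yl)-3-(3,4,5-trimethoxyphenyl)pent-1-en-1-yl N,N-di(propan-2-yl)carbamate F6 and leave 9. After separation, 9 is cyclised with MeSO3H in MeOH, coming back to the route at 10.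

Step 6. The oxocarbenium ion may be attacked by the methyl enol ether terminus of the diene instead of the silyl enol ether terminus, or the acetal may lose methanol to a 2,3-dihydrofuran. The fallback uses a nucleophile with one reactive terminus and sets out from 10. Addition of 1-(tert-butyldimethylsilyloxy)-1-methoxyethene (BF3·OEt2, CH2Cl2, −78 °C) should give methyl 2-[(4S,5S)-5-methyl-3-(prop-2-en-1-yl)-4-(3,4,5-trimethoxyphenyl)oxolan-2-yl]acetate F7. Treatment with MeNH(OMe)·HCl and i-PrMgCl in THF should give N-methoxy-N-methyl-2-[(4S,5S)-5-methyl-3-(prop-2-en-1-yl)-4-(3,4,5-trimethoxyphenyl)oxolan-2-yl]acetamide F8. Addition of (1-methoxyethenyl)lithium (from methyl vinyl ether and t-BuLi, THF, −78 °C) then gives the ketone, coming back to the route at 13.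

Further compounds
F1 | step 8 | (4S,5S)-5-methyl-3-(prop-2-en-1-yl)-4-(3,4,5-trimethoxyphenyl)oxolan-2-one | C=CCC1C(=O)O[C@@H](C)[C@@H]1c1cc(OC)c(OC)c(OC)c1
F2 | step 8 | 3-methoxybut-3-en-2-one | CC(=O)C(=C)OC
F3 | step 8 | (3R,4R,5S)-3-(2-methoxy-3-oxobutyl)-5-methyl-3-(prop-2-en-1-yl)-4-(3,4,5-trimethoxyphenyl)oxolan-2-one | C=CC[C@]1(CC(OC)C(C)=O)C(=O)O[C@@H](C)[C@@H]1c1cc(OC)c(OC)c(OC)c1
F4 | step 8 | (4R)-4-[(1R,2S)-2-hydroxy-1-(3,4,5-trimethoxyphenyl)propyl]-6-methoxy-4-(prop-2-en-1-yl)cyclohexane-1,3-dione | C=CC[C@]1([C@@H](c2cc(OC)c(OC)c(OC)c2)[C@H](C)O)CC(OC)C(=O)CC1=O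
F5 | step 4 | (1Z,3S,4R)-4-hydroxy-2-(prop-2-en-1-yl)-3-(3,4,5-trimethoxyphenyl)pent-1-en-1-yl N,N-di(propan-2-yl)carbamate | O[C@H](C)[C@H](/C(CC=C)=C\OC(=O)N(C(C)C)C(C)C)c1cc(OC)c(OC)c(OC)c1
F6 | step 4 | (1Z,3S,4R)-4-acetoxy-2-(prop-2-en-1-yl)-3-(3,4,5-trimethoxyphenyl)pent-1-en-1-yl N,N-di(propan-2-yl)carbamate | CC(=O)O[C@H](C)[C@H](/C(CC=C)=C\OC(=O)N(C(C)C)C(C)C)c1cc(OC)c(OC)c(OC)c1
F7 | step 6 | methyl 2-[(4S,5S)-5-methyl-3-(prop-2-en-1-yl)-4-(3,4,5-trimethoxyphenyl)oxolan-2-yl]acetate | C=CCC1C(CC(=O)OC)O[C@@H](C)[C@@H]1c1cc(OC)c(OC)c(OC)c1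
F8 | step 6 | N-methoxy-N-methyl-2-[(4S,5S)-5-methyl-3-(prop-2-en-1-yl)-4-(3,4,5-trimethoxyphenyl)oxolan-2-yl]acetamide | C=CCC1C(CC(=O)N(C)OC)O[C@@H](C)[C@@H]1c1cc(OC)c(OC)c(OC)c1
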